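## Retrosynthetic overview
1. The target is the erythro (anti) 7S,8R isomer. It comes from a (1S,2R)-1-aryl-2-aryloxybut-3-en-1-ol by one O3/LiBH4 operation: vinyl gives C9H2OH, methyl ester gives the side-chain CH2OH, and the aryl acetates give the catechol.
2. The key disconnection is C7–C8. Both carbons bear oxygen and are natural acceptors. C8 is therefore used with inverted polarity, as an α-aryloxyallyl anion equivalent in the form of an (E)-γ-aryloxyallyl-Bpin. It adds to 3,4-diacetoxybenzaldehyde under a chiral phosphoric acid, which sets both stereocentres at once.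
3. The (E)-γ-aryloxyallylboronate comes from an Ir–H double-bond shift of an (E)-3-aryloxyprop-1-enyl-Bpin. That comes from hydroboration of the aryl propargyl ether, made from methyl dihydroferulate and propargyl bromide.
4. No ring is formed. Both arenes are bought.

Assumption: the SMILES is read as (7S,8R), the erythro/anti series, and compounds 1 and 6 are taken as catalogue chemicals.

## Route

Step 1
Reactants: 1 methyl 3-(4-hydroxy-3-methoxyphenyl)propanoate (methyl dihydroferulate); 2 propargyl bromide
Product: 3 methyl 3-[3-methoxy-4-(prop-2-yn-1-yloxy)phenyl]propanoate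
Conditions: 2 (1.2 equiv), K2CO3 (1.5 equiv), acetone, reflux, 6 h
Reagents that add atoms: propargyl bromide C#CCBr
Why: Williamson ether synthesis, in which K2CO3 deprotonates only the phenol and the phenoxide displaces the propargylic bromide by SN2; the methyl ester is inert and no stereocentre is involved.

Step 2
Reactants: 3 methyl 3-[3-methoxy-4-(prop-2-yn-1-yloxy)phenyl]propanoate; 4 pinacolborane
Product: 5 methyl 3-(3-methoxy-4-{[(2E)-3-(4,4,5,5-tetramethyl-1,3,2-dioxaborolan-2-yl)prop-2-en-1-yl]oxy}phenyl)propanoate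
Conditions: HBpin (1.2 equiv), Cp2ZrHCl (10 mol %), Et3N (10 mol %), neat, 60 °C, 16 h
Reagents that add atoms: pinacolborane [H]B1OC(C)(C)C(C)(C)O1
Why: Zirconocene-hydride-catalysed syn-hydroboration of a terminal alkyne, in which hydrozirconation puts Zr on the terminal carbon and Zr/B exchange with HBpin gives only the (E)-1-alkenylboronate; the ester and the aryl ether react far more slowly than the alkyne.

Step 3
Reactants: 5 methyl 3-(3-methoxy-4-{[(2E)-3-(pinacolboryl)prop-2-en-1-yl]oxy}phenyl)propanoate; 6 3,4-diacetoxybenzaldehyde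
Product: 9 4-[(1S,2R)-1-hydroxy-2-{2-methoxy-4-(3-methoxy-3-oxopropyl)phenoxy}but-3-en-1-yl]benzene-1,2-diyl diacetate, via E-allylboronate 7 (not isolated), via borate ester 8 (not isolated)
Conditions: (i) [Ir(cod)(PMePh2)2]PF6 (3 mol %, H2-activated, then Ar), EtOAc, rt, 1 h; Florisil plug, swap to toluene; (ii) 6 (0.9 equiv), (R)-TRIP (5 mol %), 4 Å MS, toluene, −30 → 0 °C, 48 h; (iii) moist SiO2
Reagents that add atoms: none
Why: Proposed new method: a cationic Ir–H moves the C=C one position by insertion/β-H elimination, the same process that turns allyl aryl ethers into (E)-propenyl ethers and 3-silyloxy-1-alkenylboronates into (E)-γ-silyloxyallylboronates, so that in 7 the O-bearing carbon (normally an acceptor) becomes the nucleophilic γ-terminus of an allylboronate; (R)-TRIP then activates the boronate by H-bonding to a pinacol oxygen and to the formyl H, the closed Zimmerman–Traxler chair with E geometry gives the anti relationship, and the catalyst pocket exposes the Re face of 6 (the sense that gives (R)-1-arylbut-3-en-1-ols, which reads 1S here because C8 outranks aryl), giving 1S,2R; the closest known reaction types are phosphoric-acid-catalysed crotyl- and γ-alkoxyallylboration of aryl aldehydes and the Ir/phosphoric acid relay from 1-alkenylboronates, and the γ-aryloxy case is the new part.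

Step 4
Reactants: 9 4-[(1S,2R)-1-hydroxy-2-{2-methoxy-4-(3-methoxy-3-oxopropyl)phenoxy}but-3-en-1-yl]benzene-1,2-diyl diacetate
Product: 12 (1S,2R)-1-(3,4-dihydroxyphenyl)-2-[4-(3-hydroxypropyl)-2-methoxyphenoxy]propane-1,3-diol (CNP0319307.1), via ozonide 10 (not isolated), via aldehyde 11 (not isolated)
Conditions: O3 (1.0 equiv, Sudan Red 7B end-point), CH2Cl2, −78 °C; N2 purge; LiBH4 (6 equiv, 2 M in THF), −78 °C → rt, then MeOH (4 equiv), 12 h; aq NH4Cl to pH 4–5, MeOH co-evaporation
Reagents that add atoms: ozone [O-][O+]=O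
Why: Criegee ozonolysis of the only alkene, which reacts much faster than the arenes at −78 °C, followed by in situ hydride reduction; excess LiBH4 reduces the epimerisable α-aryloxy aldehyde as soon as it is released, so C8 and C7 are untouched, and the same reagent reduces the methyl ester to CH2OH and cleaves both aryl acetates.

## Compound list
1 | methyl 3-(4-hydroxy-3-methoxyphenyl)propanoate | COC(=O)CCc1ccc(O)c(OC)c1 | starting material
2 | propargyl bromide | C#CCBr | starting material
3 | methyl 3-[3-methoxy-4-(prop-2-yn-1-yloxy)phenyl]propanoate | COC(=O)CCc1ccc(OCC#C)c(OC)c1 | intermediate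
4 | pinacolborane | [H]B1OC(C)(C)C(C)(C)O1 | starting material
5 | methyl 3-(3-methoxy-4-{[(2E)-3-(pinacolboryl)prop-2-en-1-yl]oxy}phenyl)propanoate | COC(=O)CCc1ccc(OC/C=C/B2OC(C)(C)C(C)(C)O2)c(OC)c1 | intermediate
6 | 3,4-diacetoxybenzaldehyde | CC(=O)Oc1ccc(C=O)cc1OC(C)=O | starting material
7 | methyl 3-(3-methoxy-4-{[(1E)-3-(pinacolboryl)prop-1-en-1-yl]oxy}phenyl)propanoate, the (E)-γ-aryloxyallylboronate | COC(=O)CCc1ccc(O/C=C/CB2OC(C)(C)C(C)(C)O2)c(OC)c1 | intermediate (not isolated)
8 | O-pinacolboryl ester of 9 (1S,2R) | COC(=O)CCc1ccc(O[C@H](C=C)[C@@H](OB2OC(C)(C)C(C)(C)O2)c2ccc(OC(C)=O)c(OC(C)=O)c2)c(OC)c1 | intermediate (not isolated)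
9 | 4-[(1S,2R)-1-hydroxy-2-{2-methoxy-4-(3-methoxy-3-oxopropyl)phenoxy}but-3-en-1-yl]benzene-1,2-diyl diacetate | COC(=O)CCc1ccc(O[C@H](C=C)[C@@H](O)c2ccc(OC(C)=O)c(OC(C)=O)c2)c(OC)c1 | intermediate
10 | 1,2,4-trioxolane (secondary ozonide) of 9, C7/C8 as in 9, epimers at the trioxolane carbon | COC(=O)CCc1ccc(O[C@H](C2OCOO2)[C@@H](O)c2ccc(OC(C)=O)c(OC(C)=O)c2)c(OC)c1 | intermediate (not isolated)
11 | (2S,3S)-3-(3,4-diacetoxyphenyl)-3-hydroxy-2-[2-methoxy-4-(3-methoxy-3-oxopropyl)phenoxy]propanal (same spatial arrangement as 9) | COC(=O)CCc1ccc(O[C@H](C=O)[C@@H](O)c2ccc(OC(C)=O)c(OC(C)=O)c2)c(OC)c1 | intermediate (not isolated)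
12 | (1S,2R)-1-(3,4-dihydroxyphenyl)-2-[4-(3-hydroxypropyl)-2-methoxyphenoxy]propane-1,3-diol | COc1cc(CCCO)ccc1O[C@H](CO)[C@@H](O)c1ccc(O)c(O)c1 | target

## Count and risks
Total step count: 4. Longest linear sequence: 4 (1 → 3 → 5 → 9 → 12).

**Step 3 is the most likely to fail.**
- Risks at iridium: β-aryloxy elimination or erosion of the E geometry.
- Risks at boron: the γ-aryloxyallyl-Bpin is electronically mismatched and slow, so conversion or ee may be low.
- Fallback: relative and absolute control are separated. It sets out from 5, through 7, together with 6.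
- 7 and 6 are heated without phosphoric acid (toluene, 50 °C). The chair transition state still enforces anti and gives the racemic anti borate ester F1. Moist silica turns this into the racemic anti homoallylic alcohol F2.
- An acylative kinetic resolution follows: (S)-benzotetramisole (4 mol %), isobutyric anhydride (0.6 equiv), iPr2NEt, CHCl3, 0 °C, to about 55 % conversion. It esterifies the unwanted enantiomer to the (1R,2S)-isobutyrate F3, which is removed by chromatography.
- The unreacted alcohol is 9, where the route is rejoined.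

**Step 4 is second.**
- Risks: ozone may attack the dialkoxy ring, the ester may not reduce fully, boron may stay bound to the catechol, and the benzylic position may over-reduce through a quinone methide.
- Fallback: it sets out from 9, removes ozone, and uncouples the cleavage from the global reduction.
- Citric-acid-buffered catalytic dihydroxylation (K2OsO4, NMO, acetone/H2O) gives the vicinal diol F4.
- NaIO4 (THF/pH 7 buffer, 0 °C) cleaves F4 to 11. After extraction, 11 is reduced at once (NaBH4, THF/EtOH, −20 °C) to the primary alcohol F5, which is isolated and purified.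
- Separate treatment with LiBH4 in THF/MeOH at rt removes the ester and acetate carbonyls and arrives at 12.

**Step 2 is third.**
- Risks: internal hydrometalation followed by β-aryloxy loss back to 1, or partial reduction of the ester.
- Fallback: it sets out from 1 and avoids the alkyne altogether. The phenoxide (K2CO3, cat. NaI, DMF, 40 °C) is alkylated by SN2 with commercial (E)-2-(3-chloroprop-1-en-1-yl)-4,4,5,5-tetramethyl-1,3,2-dioxaborolane.
- This gives 5 directly, where the route is rejoined. The reagent costs much more per mole than propargyl bromide plus HBpin, so it is kept in reserve.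

## Further compounds
F1 | step 3 | racemic anti O-pinacolboryl ester (1S,2R plus 1R,2S) | COC(=O)CCc1ccc(O[C@H](C=C)[C@@H](OB2OC(C)(C)C(C)(C)O2)c2ccc(OC(C)=O)c(OC(C)=O)c2)c(OC)c1.COC(=O)CCc1ccc(O[C@@H](C=C)[C@H](OB2OC(C)(C)C(C)(C)O2)c2ccc(OC(C)=O)c(OC(C)=O)c2)c(OC)c1
F2 | step 3 | racemic anti homoallylic alcohol (9 plus its enantiomer) | COC(=O)CCc1ccc(O[C@H](C=C)[C@@H](O)c2ccc(OC(C)=O)c(OC(C)=O)c2)c(OC)c1.COC(=O)CCc1ccc(O[C@@H](C=C)[C@H](O)c2ccc(OC(C)=O)c(OC(C)=O)c2)c(OC)c1
F3 | step 3 | (1R,2S)-isobutyrate of the unwanted enantiomer | COC(=O)CCc1ccc(O[C@@H](C=C)[C@H](OC(=O)C(C)C)c2ccc(OC(C)=O)c(OC(C)=O)c2)c(OC)c1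
F4 | step 4 | vicinal diol from dihydroxylation of the vinyl group of 9 (C7/C8 as in 9, epimers at the new CHOH) | COC(=O)CCc1ccc(O[C@H](C(O)CO)[C@@H](O)c2ccc(OC(C)=O)c(OC(C)=O)c2)c(OC)c1
F5 | step 4 | 4-[(1S,2R)-1,3-dihydroxy-2-{2-methoxy-4-(3-methoxy-3-oxopropyl)phenoxy}propyl]benzene-1,2-diyl diacetate | COC(=O)CCc1ccc(O[C@H](CO)[C@@H](O)c2ccc(OC(C)=O)c(OC(C)=O)c2)c(OC)c1
F0 | step 2 | none | none
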